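## Retrosynthetic overview
1. The target comes from its MOM-protected cis-(2R,3S) precursor by one acid operation. This removes the MOM groups, cleaves a sacrificial vanillyl ether on O4, and epimerises C2 to trans through the vanillyl-type cation, with C3 in control.
2. The C6 stilbene is disconnected by a late Mizoroki–Heck coupling of a 6-bromo-dihydrobenzofuran with a protected 4-vinylguaiacol. No ring is formed here.
3. Key step: the only new ring, the dihydrofuran, is closed through the C2–C3 bond rather than a C–O bond. An enantioselective Rh(II) donor/donor-carbene 1,5-C–H insertion is run on a diaryl diazo compound carrying two identical ortho vanillyl ethers. One ether is the C–H donor and the other serves as the O4 protecting group.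
4. The carbene precursor is a hydrazone, made from a 2,6-bis(vanillyloxy)benzophenone, which comes from double SNAr on a 2,6-difluorobenzophenone.
5. The difluorobenzophenone comes from ortho-lithiated 1-bromo-3,5-difluorobenzene and 3,5-bis(MOM-oxy)benzaldehyde.

Assumption 1: the SMILES decodes as (2S,3S), with trans aryl groups and an E alkene. The route is planned for that structure.

Assumption 2: Rh2(S-PTAD)4 is taken to deliver the 3S series. The sense must be checked on bromide 13 by anomalous-dispersion X-ray, and the equally available antipode used if it is reversed.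

## Route

**Step 1**
Reactants: 1 vanillin
Product: 2 3-methoxy-4-(methoxymethoxy)benzaldehyde
Conditions: MOMCl, i-Pr2NEt, CH2Cl2, 0 °C → rt
Reagents that add atoms: chloromethyl methyl ether, COCCl
Why: Phenol O-alkylation (acetal protection); MOM survives alkoxide, hydrazine, MnO2, Rh(II) and Pd(0) and leaves under the acid used in the last step.

**Step 2**
Reactants: 2
Product: 3 [3-methoxy-4-(methoxymethoxy)phenyl]methanol
Conditions: NaBH4, MeOH, 0 °C
Reagents that add atoms: none
Why: Chemoselective borohydride reduction of the aldehyde; the acetal and aryl ethers are inert.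

**Step 3**
Reactants: 2
Product: 4 2-methoxy-1-(methoxymethoxy)-4-vinylbenzene
Conditions: Ph3PCH3Br, KOt-Bu, THF, 0 °C → rt
Reagents that add atoms: methyltriphenylphosphonium bromide, C[P+](c1ccccc1)(c1ccccc1)c1ccccc1.[Br-]
Why: Wittig methylenation of a non-enolisable aryl aldehyde gives the Heck partner already protected, which avoids handling polymerisation-prone free vinylguaiacol.

**Step 4**
Reactants: 5 3,5-dihydroxybenzaldehyde
Product: 6 3,5-bis(methoxymethoxy)benzaldehyde
Conditions: MOMCl (2.6 equiv), i-Pr2NEt, DMF, 0 °C → rt
Reagents that add atoms: chloromethyl methyl ether, COCCl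
Why: Double phenol O-alkylation, using the same protecting-group logic as step 1.

**Step 5**
Reactants: 7 1-bromo-3,5-difluorobenzene; 6
Product: 8 (±)-(4-bromo-2,6-difluorophenyl)[3,5-bis(methoxymethoxy)phenyl]methanol
Conditions: LDA, THF, −78 °C, 45 min; then 6, −78 → −40 °C; aq NH4Cl
Reagents that add atoms: none (all atoms come from 6 and 7)
Why: Directed ortho-lithiation at the C–H flanked by two fluorines (an amide base at −78 °C avoids Br/Li exchange and benzyne formation), followed by 1,2-addition; the racemic carbinol centre is erased in step 6.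

**Step 6**
Reactants: 8
Product: 9 (4-bromo-2,6-difluorophenyl)[3,5-bis(methoxymethoxy)phenyl]methanone
Conditions: Dess–Martin periodinane, NaHCO3, CH2Cl2, rt
Reagents that add atoms: none
Why: Buffered Dess–Martin oxidation of a hindered, electron-poor diaryl carbinol; the bicarbonate protects the MOM acetals.

**Step 7**
Reactants: 9; 3 (2.4 equiv)
Product: 10 {4-bromo-2,6-bis[(3-methoxy-4-(methoxymethoxy)benzyl)oxy]phenyl}[3,5-bis(methoxymethoxy)phenyl]methanone
Conditions: NaH, DMF, 0 °C; add 9; 0 → 45 °C
Reagents that add atoms: none (all new atoms come from 3)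
Why: Double SNAr in which both fluorides are ortho to the ketone and F reacts far faster than Br; the first alkoxy group is meta to the second reaction site and so does not deactivate it, and the low temperature suppresses MPV-type hydride transfer.

**Step 8**
Reactants: 10
Product: 11 hydrazone of 10 (E/Z mixture, which has no consequence)
Conditions: N2H4·H2O (30 equiv), cat. AcOH, n-BuOH, 110 °C, sealed tube, Ar
Reagents that add atoms: hydrazine hydrate, NN.O
Why: Forced hydrazone condensation on a ketone hindered on one side only; the hydrazinium acetate buffer spares the MOM groups, the ortho substituents are now poor leaving groups so indazole formation is avoided, and Ar excludes diimide.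

**Step 9 (key step)**
Reactants: 11
Product: 13 (2R,3S)-cis-6-bromo-3-[3,5-bis(methoxymethoxy)phenyl]-2-[3-methoxy-4-(methoxymethoxy)phenyl]-4-{[3-methoxy-4-(methoxymethoxy)benzyl]oxy}-2,3-dihydrobenzofuran, formed via 12, the corresponding diaryldiazomethane (not isolated)
Conditions: activated MnO2 (10 equiv), CH2Cl2, rt, 1 h (→ 12); then Rh2(S-PTAD)4 (1 mol %), 0 °C, one pot
Reagents that add atoms: none
Why: Hydrazone dehydrogenation followed by enantioselective Rh(II) donor/donor-carbene 1,5-C–H insertion, in which the twisted 2,6-dialkoxyaryl ring holds either of two degenerate, strongly activated OCH2Ar C–H bonds over the carbene; hydride-transfer-like insertion inside the chiral carboxylate pocket sets C3 (S) under catalyst control and C2 (R) through the intrinsic cis preference, and the only extension of known scope is the second ortho ether, with only the C3 ee mattering because C2 is re-equilibrated in step 11.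

**Step 10**
Reactants: 13; 4
Product: 14 (2R,3S)-cis-3-[3,5-bis(methoxymethoxy)phenyl]-2-[3-methoxy-4-(methoxymethoxy)phenyl]-4-{[3-methoxy-4-(methoxymethoxy)benzyl]oxy}-6-[(E)-3-methoxy-4-(methoxymethoxy)styryl]-2,3-dihydrobenzofuran
Conditions: Pd2(dba)3 (2.5 mol %), [HP(t-Bu)3]BF4 (6 mol %), Cy2NMe, dioxane, 80 °C
Reagents that add atoms: none (all new atoms come from 4)
Why: Mizoroki–Heck coupling of an unhindered 3,5-dioxygenated aryl bromide through the neutral pathway gives β-arylation and the E-stilbene; the ethers, acetals and both sp3 stereocentres are untouched by the amine base.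

**Step 11**
Reactants: 14
Product: 15 bisisorhapontigenin B, (2S,3S)-trans
Conditions: 3 M aq HCl, i-PrOH/THF (1:1), 50 °C, Ar, dark; no carbon-nucleophile scavenger
Reagents that add atoms: none (water and i-PrOH end up only in by-products)
Why: Acid acetal hydrolysis removes all the MOM groups while SN1 acidolysis ionises both vanillyl–OAr bonds; the primary O4-vanillyl cation is lost to solvent and frees the C4 phenol, whereas the hindered C2 cation is recaptured by either equivalent ortho phenol (reversible 5-ring closure), draining cis to the more stable trans isomer so that C2 becomes S under control of the untouched C3 (S).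

## Compound list
1 | vanillin | COc1cc(C=O)ccc1O | starting material
2 | 3-methoxy-4-(methoxymethoxy)benzaldehyde | COCOc1ccc(C=O)cc1OC | intermediate
3 | [3-methoxy-4-(methoxymethoxy)phenyl]methanol | COCOc1ccc(CO)cc1OC | intermediate
4 | 2-methoxy-1-(methoxymethoxy)-4-vinylbenzene | COCOc1ccc(C=C)cc1OC | intermediate
5 | 3,5-dihydroxybenzaldehyde | O=Cc1cc(O)cc(O)c1 | starting material
6 | 3,5-bis(methoxymethoxy)benzaldehyde | COCOc1cc(C=O)cc(OCOC)c1 | intermediate
7 | 1-bromo-3,5-difluorobenzene | Fc1cc(Br)cc(F)c1 | starting material
8 | (±)-(4-bromo-2,6-difluorophenyl)[3,5-bis(MOM-oxy)phenyl]methanol | OC(c1c(F)cc(Br)cc1F)c1cc(OCOC)cc(OCOC)c1 | intermediate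
9 | (4-bromo-2,6-difluorophenyl)[3,5-bis(MOM-oxy)phenyl]methanone | O=C(c1c(F)cc(Br)cc1F)c1cc(OCOC)cc(OCOC)c1 | intermediate
10 | bis(vanillyl ether) benzophenone | O=C(c1c(OCc2ccc(OCOC)c(OC)c2)cc(Br)cc1OCc1ccc(OCOC)c(OC)c1)c1cc(OCOC)cc(OCOC)c1 | intermediate
11 | hydrazone of 10 | NN=C(c1c(OCc2ccc(OCOC)c(OC)c2)cc(Br)cc1OCc1ccc(OCOC)c(OC)c1)c1cc(OCOC)cc(OCOC)c1 | intermediate
12 | diaryldiazomethane (not isolated) | [N-]=[N+]=C(c1c(OCc2ccc(OCOC)c(OC)c2)cc(Br)cc1OCc1ccc(OCOC)c(OC)c1)c1cc(OCOC)cc(OCOC)c1 | intermediate
13 | (2R,3S)-cis-6-bromo dihydrobenzofuran | Brc1cc(OCc2ccc(OCOC)c(OC)c2)c2c(c1)O[C@@H](c1ccc(OCOC)c(OC)c1)[C@H]2c1cc(OCOC)cc(OCOC)c1 | intermediate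
14 | (2R,3S)-cis, E-stilbene, penta-MOM, O4-vanillyl | COCOc1ccc(/C=C/c2cc(OCc3ccc(OCOC)c(OC)c3)c3c(c2)O[C@@H](c2ccc(OCOC)c(OC)c2)[C@H]3c2cc(OCOC)cc(OCOC)c2)cc1OC | intermediate
15 | bisisorhapontigenin B, (2S,3S) | COc1cc(/C=C/c2cc(O)c3c(c2)O[C@H](c2ccc(O)c(OC)c2)[C@H]3c2cc(O)cc(O)c2)ccc1O | target

## Summary
Total step count: 11, counting step 9 as one pot.
Longest linear sequence: 8 steps (5 → 6 → 8 → 9 → 10 → 11 → 13 → 14 → 15).

Three steps most likely to fail:

1. **Step 9.** The di-ortho-substituted diaryl carbene may form slowly, may divert to azine or ketone, or may give eroded ee.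
   Fallback: abandon C–H insertion. Generate the o-quinone methide from (4-bromo-2,6-dihydroxyphenyl)[3,5-bis(MOM-oxy)phenyl]methanol and trap it in a [4+1] annulation with the ylide of an enantiopure isothiocineole-derived vanillyl sulfonium salt. This forms C2–C3 and C2–O together and gives the trans ring directly.

2. **Step 8.** Hydrazone formation on the 2,6-dialkoxybenzophenone may be too slow.
   Fallback: avoid the ketone altogether.
   - Run the double SNAr of 3 on 4-bromo-2,6-difluorobenzonitrile.
   - Add 3,5-bis(MOM-oxy)phenylmagnesium bromide to give the stable N–H ketimine.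
   - Convert the ketimine to 11 by mild transimination with hydrazine.

3. **Step 11.** The triple acid cascade could give incomplete vanillyl loss, E1 leakage to the triarylethylene, or solvent adducts.
   Fallback: move from the cationic to the anionic quinone-methide manifold.
   - Strip the MOM groups under mild conditions (ZnBr2/n-PrSH, 0 °C).
   - Treat the polyphenol with K2CO3/MeOH. The p-hydroxybenzyl aryl ether on O4 then leaves by 1,6-elimination, and C2 epimerises through reversible ring-opening to the p-quinone methide.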